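**Retrosynthetic overview**
1. Target 25 comes from 24 and 23 by acetylation and desilylation. The side chain of 23 is made by B-alkyl Suzuki coupling (C12–C13) of vinyl compound 21 with enol triflate 2. The vinyl group of 21 comes from the C11 ester of adduct 18.
2. The strategy rests on ring B: a cyclohexene (C6=C7) whose C8 carries the exocyclic C17 methylene and whose C9 carries C11. This is the adduct pattern of a vinylallene C17=C8=C7–C6=C5 with a C9=C10 (E)-enoate. An intramolecular Diels–Alder reaction of 17 forms C5–C10 and C8–C9, so rings A and B close in the same step.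
3. Vinylallene 17 comes from aldehyde 11 by Takai iodo-olefination, Sonogashira coupling with propargyl alcohol and reductive 1,3-transposition to the allene.
4. The quaternary C4 of 11 comes from epoxy silyl ether 10 by a stereospecific 1,2-shift of the siloxymethyl group; 10 comes from (E)-allylic alcohol 8 by Sharpless epoxidation.
5. Alcohol 8 comes from dienol 6 and enol triflate 2 by B-alkyl Suzuki coupling (C1–C10); 6 is made from pent-1-en-4-yne and 2 from methyl acetoacetate.

Key step: step 10

Remark: the bicyclic compounds are discussed with labdane numbering (decalin C1–C10, C11 on C9, C17 the methylene on C8, C18 the oxygen-bearing carbon and C19 the methyl on C4, C20 the methyl on C10), and the same numbers are used for the open-chain atoms that become these positions. The target SMILES requires the C4 methyl, the C10 methyl and the C9 side chain on one face, and H5, H9 and CH2OAc on the other.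

**Step 1**
Reactants: 1 methyl acetoacetate
Product: 2 methyl (2E)-3-{[(trifluoromethyl)sulfonyl]oxy}but-2-enoate
Conditions: Tf2O, aq. Me4NOH, hexanes, 5 → 23 °C
Reagents that add atoms: trifluoromethanesulfonic anhydride, O=S(=O)(OS(=O)(=O)C(F)(F)F)C(F)(F)F
Why: Enol triflation of a β-keto ester under biphasic conditions with a non-chelating ammonium counter-ion should trap the open enolate and give the (E)-enol triflate (triflate trans to the ester), the geometry needed for the two stereoretentive couplings.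

**Step 2**
Reactants: 3 pent-1-en-4-yne
Product: 6 (2E)-3-methylhexa-2,5-dien-1-ol, via alkenyldimethylalane 4 (not isolated), via lithium alkenylaluminate 5 (not isolated)
Conditions: Me3Al, Cp2ZrCl2 (0.25 equiv), CH2Cl2, 0 → 23 °C; then n-BuLi, THF, −78 °C; (CH2O)n, −78 → 23 °C
Reagents that add atoms: trimethylaluminium, C[Al](C)C; paraformaldehyde (as formaldehyde), C=O
Why: Zirconium-catalysed syn methylalumination of the terminal alkyne (Negishi carboalumination) puts the methyl on the internal carbon cis to aluminium, and the derived aluminate adds to formaldehyde with retention to give the (E)-allylic alcohol, the isolated terminal alkene being inert to this reagent pair.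

**Step 3**
Reactants: 6 (2E)-3-methylhexa-2,5-dien-1-ol; 2 methyl (2E)-3-{[(trifluoromethyl)sulfonyl]oxy}but-2-enoate
Product: 8 methyl (2E,7E)-9-hydroxy-3,7-dimethylnona-2,7-dienoate, via bis-boryl intermediate 7 (not isolated)
Conditions: 9-BBN (2.2 equiv), THF, 0 → 23 °C; then aq. K3PO4, 2, Pd(dppf)Cl2 (cat.), DMF, 23 °C
Reagents that add atoms: none
Why: 9-BBN adds anti-Markovnikov to the monosubstituted alkene far faster than to the trisubstituted one (the second equivalent is taken up by the hydroxyl group), and the B-alkyl Suzuki–Miyaura coupling with the enol triflate forms C1–C10 with retention of the (E) geometry.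

**Step 4**
Reactants: 8 methyl (2E,7E)-9-hydroxy-3,7-dimethylnona-2,7-dienoate
Product: 9 methyl (2E)-6-[(2R,3R)-3-(hydroxymethyl)-2-methyloxiran-2-yl]-3-methylhex-2-enoate
Conditions: Ti(Oi-Pr)4 (cat.), D-(−)-diethyl tartrate (cat.), t-BuOOH, 4 Å MS, CH2Cl2, −20 °C
Reagents that add atoms: tert-butyl hydroperoxide, CC(C)(C)OO
Why: Sharpless asymmetric epoxidation of a geraniol-type (E)-3,3-disubstituted allylic alcohol with the D-tartrate should deliver oxygen to the face that gives the (2R,3R)-epoxide (both new stereocentres under reagent control), and the electron-poor enoate is not epoxidised.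

**Step 5**
Reactants: 9 methyl (2E)-6-[(2R,3R)-3-(hydroxymethyl)-2-methyloxiran-2-yl]-3-methylhex-2-enoate
Product: 10 methyl (2E)-6-[(2R,3R)-3-({[tert-butyl(dimethyl)silyl]oxy}methyl)-2-methyloxiran-2-yl]-3-methylhex-2-enoate
Conditions: TBSCl, imidazole, DMF, 23 °C
Reagents that add atoms: tert-butyldimethylsilyl chloride, CC(C)(C)[Si](C)(C)Cl
Why: Standard silylation of the primary alcohol gives the bulky, weakly coordinating silyl ether that the rearrangement of step 6 and the cycloaddition of step 10 both need.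

**Step 6**
Reactants: 10 methyl (2E)-6-[(2R,3R)-3-({[tert-butyl(dimethyl)silyl]oxy}methyl)-2-methyloxiran-2-yl]-3-methylhex-2-enoate
Product: 11 methyl (2E,7R)-7-({[tert-butyl(dimethyl)silyl]oxy}methyl)-3,7-dimethyl-8-oxooct-2-enoate
Conditions: MeAl(OAr)2 (Ar = 4-bromo-2,6-di-tert-butylphenyl; 2.2 equiv, made in the flask from Me3Al and ArOH), CH2Cl2, −78 °C
Reagents that add atoms: none
Why: The bulky aluminium Lewis acid opens the epoxide at its fully substituted carbon and the siloxymethyl group migrates anti to the departing oxygen (semipinacol-type rearrangement of an epoxy silyl ether to a β-siloxy aldehyde), so the epoxide chirality is transferred with inversion to the new quaternary C4, the second equivalent of reagent being there for the ester carbonyl.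

**Step 7**
Reactants: 11 methyl (2E,7R)-7-({[tert-butyl(dimethyl)silyl]oxy}methyl)-3,7-dimethyl-8-oxooct-2-enoate
Product: 12 methyl (2E,7S,8E)-7-({[tert-butyl(dimethyl)silyl]oxy}methyl)-9-iodo-3,7-dimethylnona-2,8-dienoate
Conditions: CrCl2, CHI3, THF, 0 → 23 °C
Reagents that add atoms: iodoform, IC(I)I
Why: Takai iodo-olefination of the non-enolisable α-quaternary aldehyde should give the (E)-vinyl iodide (C5=C6) and leaves the enoate and silyl ether untouched (the descriptor at C4 changes only through priorities).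

**Step 8**
Reactants: 12 methyl (2E,7S,8E)-7-({[tert-butyl(dimethyl)silyl]oxy}methyl)-9-iodo-3,7-dimethylnona-2,8-dienoate; 13 prop-2-yn-1-ol
Product: 14 methyl (2E,7S,8E)-7-({[tert-butyl(dimethyl)silyl]oxy}methyl)-12-hydroxy-3,7-dimethyldodeca-2,8-dien-10-ynoate
Conditions: Pd(PPh3)2Cl2 (cat.), CuI (cat.), Et3N, THF, 23 °C
Reagents that add atoms: none
Why: Sonogashira coupling of a vinyl iodide with a terminal alkyne proceeds with retention of the (E) geometry and tolerates the free propargylic alcohol.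

**Step 9**
Reactants: 14 methyl (2E,7S,8E)-7-({[tert-butyl(dimethyl)silyl]oxy}methyl)-12-hydroxy-3,7-dimethyldodeca-2,8-dien-10-ynoate
Product: 17 methyl (2E,7S,8E)-7-({[tert-butyl(dimethyl)silyl]oxy}methyl)-3,7-dimethyldodeca-2,8,10,11-tetraenoate, via propargylic sulfonylhydrazine 15 (not isolated), via propargylic diazene 16 (not isolated)
Conditions: 2-nitrobenzenesulfonohydrazide, PPh3, diethyl azodicarboxylate, THF, −15 → 23 °C
Reagents that add atoms: none
Why: In the Myers allene synthesis a Mitsunobu displacement of the primary propargylic alcohol by the arenesulfonylhydrazide is followed by loss of sulfinic acid and a retro-ene loss of N2 from the diazene, which moves hydrogen to C7 and gives the terminal allene below room temperature, mild enough to keep the tethered enoate from reacting.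

**Step 10**
Reactants: 17 methyl (2E,7S,8E)-7-({[tert-butyl(dimethyl)silyl]oxy}methyl)-3,7-dimethyldodeca-2,8,10,11-tetraenoate
Product: 18 methyl (1R,4aS,5S,8aR)-5-({[tert-butyl(dimethyl)silyl]oxy}methyl)-5,8a-dimethyl-2-methylidene-1,2,4a,5,6,7,8,8a-octahydronaphthalene-1-carboxylate (trans-fused; labdane positions 4S,5S,9R,10R)
Conditions: Me2AlCl (1.5 equiv), CH2Cl2 (0.01 M), −40 → 0 °C
Reagents that add atoms: none
Why: Me2AlCl binds the ester and lowers the LUMO of the C9=C10 enoate, which then adds in a concerted, asynchronous [4+2] to the s-cis diene C5=C6–C7=C8 (the proximal allene bond), forming C8–C9 and C5–C10 while the orthogonal C8=C17 bond is left as the exocyclic methylene. The closest known reactions are intramolecular Diels–Alder reactions of vinylallenes and Lewis-acid-promoted cyclisations of 1,7,9-decatrienoates to trans-fused octalins. Ring A closes as the C4–C3–C2–C1 tether folds into a chair between diene terminus C5 and dienophile carbon C10 with the tether exo, and ring B is the cyclohexene formed by the cycloaddition itself. The cis relation of C20 and C11 at C10/C9 follows from suprafacial addition to the (E)-enoate, the trans ring fusion (H5 anti to C20) from the transition state with the ester endo on the (E)-C5=C6 diene, and the absolute sense of C5, C9 and C10 from C4, the dienophile adding to the diene face that carries the C4 methyl (1,3 to the C10 methyl) while CH2OTBS points away. Two selectivities are needed: endo over exo, supported by the aluminium-bound ester, the fixed alkene geometries and the C17–H that projects over the reacting face and disfavours an exo ester, and π-facial selectivity, which rests only on the size difference between CH3 and CH2OTBS at C4 with a silyl ether that does not chelate aluminium and is therefore expected to be modest, so that the diastereomer with the C4 groups interchanged relative to the new centres would be removed by chromatography here or at 19. The quaternary C4 has no hydrogen, so the vinylallene cannot undergo a [1,5]-hydrogen shift, and high dilution suppresses its dimerisation.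

**Step 11**
Reactants: 18 methyl (1R,4aS,5S,8aR)-5-({[tert-butyl(dimethyl)silyl]oxy}methyl)-5,8a-dimethyl-2-methylidene-1,2,4a,5,6,7,8,8a-octahydronaphthalene-1-carboxylate
Product: 19 [(1R,4aS,5S,8aR)-5-({[tert-butyl(dimethyl)silyl]oxy}methyl)-5,8a-dimethyl-2-methylidene-1,2,4a,5,6,7,8,8a-octahydronaphthalen-1-yl]methanol
Conditions: i-Bu2AlH, CH2Cl2, −78 → 0 °C
Reagents that add atoms: none
Why: Ester reduction with a Lewis-acidic, non-basic hydride gives the C11 alcohol without enolising the ester, whose α-hydrogen (H9) is allylic to the diene and would otherwise allow C8=C17 to move into conjugation.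

**Step 12**
Reactants: 19 [(1R,4aS,5S,8aR)-5-({[tert-butyl(dimethyl)silyl]oxy}methyl)-5,8a-dimethyl-2-methylidene-1,2,4a,5,6,7,8,8a-octahydronaphthalen-1-yl]methanol
Product: 20 (1R,4aS,5S,8aR)-5-({[tert-butyl(dimethyl)silyl]oxy}methyl)-5,8a-dimethyl-2-methylidene-1,2,4a,5,6,7,8,8a-octahydronaphthalene-1-carbaldehyde
Conditions: Dess–Martin periodinane, NaHCO3, CH2Cl2, 0 °C
Reagents that add atoms: none
Why: Buffered Dess–Martin oxidation is neutral and fast, so the β,γ-unsaturated aldehyde should be obtained without epimerisation at C9 or double-bond migration and is used at once.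

**Step 13**
Reactants: 20 (1R,4aS,5S,8aR)-5-({[tert-butyl(dimethyl)silyl]oxy}methyl)-5,8a-dimethyl-2-methylidene-1,2,4a,5,6,7,8,8a-octahydronaphthalene-1-carbaldehyde
Product: 21 (1R,4aS,5S,8aS)-5-({[tert-butyl(dimethyl)silyl]oxy}methyl)-1-ethenyl-5,8a-dimethyl-2-methylidene-1,2,4a,5,6,7,8,8a-octahydronaphthalene
Conditions: Ph3PCH3Br, KN(SiMe3)2, THF, 0 °C; then 20, −78 → 0 °C
Reagents that add atoms: methyltriphenylphosphonium bromide, C[P+](c1ccccc1)(c1ccccc1)c1ccccc1.[Br-]
Why: Wittig methylenation at low temperature adds to the aldehyde carbonyl much faster than the ylide can remove the hindered tertiary H9, giving the C11=C12 vinyl group with C9 unchanged (the 8a descriptor changes only through priorities).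

**Step 14**
Reactants: 21 (1R,4aS,5S,8aS)-5-({[tert-butyl(dimethyl)silyl]oxy}methyl)-1-ethenyl-5,8a-dimethyl-2-methylidene-1,2,4a,5,6,7,8,8a-octahydronaphthalene; 2 methyl (2E)-3-{[(trifluoromethyl)sulfonyl]oxy}but-2-enoate
Product: 23 methyl (2E)-5-[(1R,4aS,5S,8aS)-5-({[tert-butyl(dimethyl)silyl]oxy}methyl)-5,8a-dimethyl-2-methylidene-1,2,4a,5,6,7,8,8a-octahydronaphthalen-1-yl]-3-methylpent-2-enoate, via alkylborane 22 (not isolated)
Conditions: 9-BBN (1.2 equiv), THF, 0 → 23 °C; then aq. K3PO4, 2, Pd(dppf)Cl2 (cat.), DMF, 23 °C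
Reagents that add atoms: none
Why: 9-BBN should add to the monosubstituted C11=C12 bond in preference to the conjugated diene, whose exocyclic terminus is deactivated by conjugation and flanked by C7 and C9, and the B-alkyl Suzuki–Miyaura coupling then forms C12–C13 with retention, fixing the (13E)-enoate.

**Step 15**
Reactants: 23 methyl (2E)-5-[(1R,4aS,5S,8aS)-5-({[tert-butyl(dimethyl)silyl]oxy}methyl)-5,8a-dimethyl-2-methylidene-1,2,4a,5,6,7,8,8a-octahydronaphthalen-1-yl]-3-methylpent-2-enoate
Product: 24 methyl (2E)-5-[(1R,4aS,5S,8aS)-5-(hydroxymethyl)-5,8a-dimethyl-2-methylidene-1,2,4a,5,6,7,8,8a-octahydronaphthalen-1-yl]-3-methylpent-2-enoate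
Conditions: Bu4NF, AcOH, THF, 23 → 40 °C
Reagents that add atoms: none
Why: Fluoride cleaves the neopentyl silyl ether, and the acetic acid buffer keeps the medium from deprotonating the enoate or moving the diene.

**Step 16**
Reactants: 24 methyl (2E)-5-[(1R,4aS,5S,8aS)-5-(hydroxymethyl)-5,8a-dimethyl-2-methylidene-1,2,4a,5,6,7,8,8a-octahydronaphthalen-1-yl]-3-methylpent-2-enoate
Product: 25 methyl (2E)-5-[(1R,4aS,5S,8aS)-5-[(acetyloxy)methyl]-5,8a-dimethyl-2-methylidene-1,2,4a,5,6,7,8,8a-octahydronaphthalen-1-yl]-3-methylpent-2-enoate (CNP0148290.1)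
Conditions: Ac2O, pyridine, DMAP (cat.), CH2Cl2, 23 °C
Reagents that add atoms: acetic anhydride, CC(=O)OC(C)=O
Why: DMAP-catalysed acylation of the primary neopentyl alcohol is a routine esterification that touches no stereocentre.

**Compound list**
1 | methyl acetoacetate | COC(=O)CC(C)=O | starting material
2 | methyl (2E)-3-{[(trifluoromethyl)sulfonyl]oxy}but-2-enoate | COC(=O)/C=C(\C)OS(=O)(=O)C(F)(F)F | intermediate
3 | pent-1-en-4-yne | C=CCC#C | starting material
4 | dimethyl[(1E)-2-methylpenta-1,4-dien-1-yl]alumane | C=CC/C(C)=C/[Al](C)C | intermediate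
5 | lithium butyl(dimethyl)[(1E)-2-methylpenta-1,4-dien-1-yl]aluminate | [Li+].CCCC[Al-](C)(C)/C=C(\C)CC=C | intermediate
6 | (2E)-3-methylhexa-2,5-dien-1-ol | C=CC/C(C)=C/CO | intermediate
7 | 9-[(4E)-6-(9-borabicyclo[3.3.1]nonan-9-yloxy)-4-methylhex-4-en-1-yl]-9-borabicyclo[3.3.1]nonane | C/C(CCCB1C2CCCC1CCC2)=C\COB1C2CCCC1CCC2 | intermediate
8 | methyl (2E,7E)-9-hydroxy-3,7-dimethylnona-2,7-dienoate | OC/C=C(C)/CCC/C(C)=C/C(=O)OC | intermediate
9 | methyl (2E)-6-[(2R,3R)-3-(hydroxymethyl)-2-methyloxiran-2-yl]-3-methylhex-2-enoate | OC[C@H]1O[C@]1(C)CCC/C(C)=C/C(=O)OC | intermediate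
10 | methyl (2E)-6-[(2R,3R)-3-({[tert-butyl(dimethyl)silyl]oxy}methyl)-2-methyloxiran-2-yl]-3-methylhex-2-enoate | CC(C)(C)[Si](C)(C)OC[C@H]1O[C@]1(C)CCC/C(C)=C/C(=O)OC | intermediate
11 | methyl (2E,7R)-7-({[tert-butyl(dimethyl)silyl]oxy}methyl)-3,7-dimethyl-8-oxooct-2-enoate | O=C[C@@](C)(CO[Si](C)(C)C(C)(C)C)CCC/C(C)=C/C(=O)OC | intermediate
12 | methyl (2E,7S,8E)-7-({[tert-butyl(dimethyl)silyl]oxy}methyl)-9-iodo-3,7-dimethylnona-2,8-dienoate | I/C=C/[C@@](C)(CO[Si](C)(C)C(C)(C)C)CCC/C(C)=C/C(=O)OC | intermediate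
13 | prop-2-yn-1-ol | OCC#C | starting material
14 | methyl (2E,7S,8E)-7-({[tert-butyl(dimethyl)silyl]oxy}methyl)-12-hydroxy-3,7-dimethyldodeca-2,8-dien-10-ynoate | OCC#C/C=C/[C@@](C)(CO[Si](C)(C)C(C)(C)C)CCC/C(C)=C/C(=O)OC | intermediate
15 | methyl (2E,7S,8E)-7-({[tert-butyl(dimethyl)silyl]oxy}methyl)-3,7-dimethyl-12-[1-(2-nitrobenzenesulfonyl)hydrazin-1-yl]dodeca-2,8-dien-10-ynoate | NN(CC#C/C=C/[C@@](C)(CO[Si](C)(C)C(C)(C)C)CCC/C(C)=C/C(=O)OC)S(=O)(=O)c1ccccc1[N+](=O)[O-] | intermediate
16 | methyl (2E,7S,8E)-7-({[tert-butyl(dimethyl)silyl]oxy}methyl)-12-diazenyl-3,7-dimethyldodeca-2,8-dien-10-ynoate | N=NCC#C/C=C/[C@@](C)(CO[Si](C)(C)C(C)(C)C)CCC/C(C)=C/C(=O)OC | intermediate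
17 | methyl (2E,7S,8E)-7-({[tert-butyl(dimethyl)silyl]oxy}methyl)-3,7-dimethyldodeca-2,8,10,11-tetraenoate | C=C=C/C=C/[C@@](C)(CO[Si](C)(C)C(C)(C)C)CCC/C(C)=C/C(=O)OC | intermediate
18 | methyl (1R,4aS,5S,8aR)-5-({[tert-butyl(dimethyl)silyl]oxy}methyl)-5,8a-dimethyl-2-methylidene-1,2,4a,5,6,7,8,8a-octahydronaphthalene-1-carboxylate | C=C1C=C[C@@H]2[C@@](C)(CO[Si](C)(C)C(C)(C)C)CCC[C@@]2(C)[C@@H]1C(=O)OC | intermediate
19 | [(1R,4aS,5S,8aR)-5-({[tert-butyl(dimethyl)silyl]oxy}methyl)-5,8a-dimethyl-2-methylidene-1,2,4a,5,6,7,8,8a-octahydronaphthalen-1-yl]methanol | C=C1C=C[C@@H]2[C@@](C)(CO[Si](C)(C)C(C)(C)C)CCC[C@@]2(C)[C@@H]1CO | intermediate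
20 | (1R,4aS,5S,8aR)-5-({[tert-butyl(dimethyl)silyl]oxy}methyl)-5,8a-dimethyl-2-methylidene-1,2,4a,5,6,7,8,8a-octahydronaphthalene-1-carbaldehyde | C=C1C=C[C@@H]2[C@@](C)(CO[Si](C)(C)C(C)(C)C)CCC[C@@]2(C)[C@@H]1C=O | intermediate
21 | (1R,4aS,5S,8aS)-5-({[tert-butyl(dimethyl)silyl]oxy}methyl)-1-ethenyl-5,8a-dimethyl-2-methylidene-1,2,4a,5,6,7,8,8a-octahydronaphthalene | C=C1C=C[C@@H]2[C@@](C)(CO[Si](C)(C)C(C)(C)C)CCC[C@@]2(C)[C@@H]1C=C | intermediate
22 | 9-{2-[(1R,4aS,5S,8aS)-5-({[tert-butyl(dimethyl)silyl]oxy}methyl)-5,8a-dimethyl-2-methylidene-1,2,4a,5,6,7,8,8a-octahydronaphthalen-1-yl]ethyl}-9-borabicyclo[3.3.1]nonane | C=C1C=C[C@@H]2[C@@](C)(CO[Si](C)(C)C(C)(C)C)CCC[C@@]2(C)[C@@H]1CCB1C2CCCC1CCC2 | intermediate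
23 | methyl (2E)-5-[(1R,4aS,5S,8aS)-5-({[tert-butyl(dimethyl)silyl]oxy}methyl)-5,8a-dimethyl-2-methylidene-1,2,4a,5,6,7,8,8a-octahydronaphthalen-1-yl]-3-methylpent-2-enoate | C=C1C=C[C@@H]2[C@@](C)(CO[Si](C)(C)C(C)(C)C)CCC[C@@]2(C)[C@@H]1CC/C(C)=C/C(=O)OC | intermediate
24 | methyl (2E)-5-[(1R,4aS,5S,8aS)-5-(hydroxymethyl)-5,8a-dimethyl-2-methylidene-1,2,4a,5,6,7,8,8a-octahydronaphthalen-1-yl]-3-methylpent-2-enoate | C=C1C=C[C@@H]2[C@@](C)(CO)CCC[C@@]2(C)[C@@H]1CC/C(C)=C/C(=O)OC | intermediate
25 | methyl (2E)-5-[(1R,4aS,5S,8aS)-5-[(acetyloxy)methyl]-5,8a-dimethyl-2-methylidene-1,2,4a,5,6,7,8,8a-octahydronaphthalen-1-yl]-3-methylpent-2-enoate | C=C1C=C[C@@H]2[C@@](C)(COC(C)=O)CCC[C@@]2(C)[C@@H]1CC/C(C)=C/C(=O)OC | target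

**Total step count:** 16. **Longest linear sequence:** 15 steps (3 → 25, steps 2–16); step 1 supplies coupling partner 2, which is used in steps 3 and 14.

**Steps most likely to fail**

Step 10. Addition at the fully substituted C10 next to the quaternary C4 may be slow, so that the Lewis acid oligomerises the vinylallene and the endo and π-facial preferences erode. The fallback changes the dienophile to the more electrophilic enal and sets out from 17. Reduction with i-Bu2AlH (CH2Cl2, −78 °C) should give the allenic dienol F1. Oxidation with MnO2 should give the allenic enal F2 with the (E) geometry kept. The enal should then cyclise on gentle warming or with a substoichiometric amount of Me2AlCl through the same endo transition state to aldehyde 20. The route is rejoined at 20 for step 13, and steps 11 and 12 are no longer needed.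

Step 6. Hydride may migrate in place of the siloxymethyl group (giving an α-silyloxy ketone), or the ester may hold back the aluminium reagent so that the epoxide is not opened cleanly. The fallback builds the quaternary centre by enzymatic desymmetrisation and sets out from enol triflate 2 and the commercial malonate F3.
- Diethyl 2-methyl-2-(prop-2-en-1-yl)propanedioate F3 is reduced with LiAlH4 to the prochiral diol F4.
- Transesterification with vinyl acetate, catalysed by a lipase selected to acylate the pro-R arm, gives the (R)-monoacetate F5.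
- Silylation (TBSCl, imidazole) gives the silyl ether acetate F6.
- Hydroboration with 9-BBN gives the alkylborane F7, which is coupled with 2 as in step 3 to the acetoxy enoate F8.
- Methanolysis of the acetate (K2CO3, MeOH) gives the primary alcohol F9.
- Dess–Martin oxidation of F9 returns the route to aldehyde 11.

Step 13. The basic ylide may enolise the β,γ-unsaturated aldehyde, epimerising C9 or drawing C8=C17 into conjugation, and the hydroboration that follows depends on discriminating the new vinyl group from the diene. The fallback avoids the aldehyde and sets out from alcohol 19 and methyl acetoacetate 1.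
- I2, PPh3 and imidazole convert 19 into the C11 iodide F10.
- The acetoacetate dianion F11 (from 1 with NaH, then n-BuLi, THF, 0 °C) is alkylated at its terminal carbon by F10 to give the β-keto ester F12.
- Enol triflation with Tf2O and aqueous LiOH in toluene gives the (Z)-enol triflate F13 through the chelated enolate.
- Iron-catalysed cross-coupling with MeMgBr (Fe(acac)3 cat., THF/NMP, −30 °C) replaces the triflate by methyl with retention and returns the route to 23.

**Further compounds**
F1 | step 10 | (2E,7S,8E)-7-({[tert-butyl(dimethyl)silyl]oxy}methyl)-3,7-dimethyldodeca-2,8,10,11-tetraen-1-ol | C=C=C/C=C/[C@@](C)(CO[Si](C)(C)C(C)(C)C)CCC/C(C)=C/CO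
F2 | step 10 | (2E,7S,8E)-7-({[tert-butyl(dimethyl)silyl]oxy}methyl)-3,7-dimethyldodeca-2,8,10,11-tetraenal | C=C=C/C=C/[C@@](C)(CO[Si](C)(C)C(C)(C)C)CCC/C(C)=C/C=O
F3 | step 6 | diethyl 2-methyl-2-(prop-2-en-1-yl)propanedioate | CCOC(=O)C(C)(CC=C)C(=O)OCC
F4 | step 6 | 2-methyl-2-(prop-2-en-1-yl)propane-1,3-diol | OCC(C)(CO)CC=C
F5 | step 6 | (2R)-2-(hydroxymethyl)-2-methylpent-4-en-1-yl acetate | CC(=O)OC[C@@](C)(CO)CC=C
F6 | step 6 | (2S)-2-({[tert-butyl(dimethyl)silyl]oxy}methyl)-2-methylpent-4-en-1-yl acetate | CC(=O)OC[C@@](C)(CO[Si](C)(C)C(C)(C)C)CC=C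
F7 | step 6 | (2S)-5-(9-borabicyclo[3.3.1]nonan-9-yl)-2-({[tert-butyl(dimethyl)silyl]oxy}methyl)-2-methylpentyl acetate | CC(=O)OC[C@@](C)(CO[Si](C)(C)C(C)(C)C)CCCB1C2CCCC1CCC2
F8 | step 6 | methyl (2E,7S)-8-(acetyloxy)-7-({[tert-butyl(dimethyl)silyl]oxy}methyl)-3,7-dimethyloct-2-enoate | CC(=O)OC[C@@](C)(CO[Si](C)(C)C(C)(C)C)CCC/C(C)=C/C(=O)OC
F9 | step 6 | methyl (2E,7S)-7-({[tert-butyl(dimethyl)silyl]oxy}methyl)-8-hydroxy-3,7-dimethyloct-2-enoate | OC[C@@](C)(CO[Si](C)(C)C(C)(C)C)CCC/C(C)=C/C(=O)OC
F10 | step 13 | (1R,4aS,5S,8aR)-5-({[tert-butyl(dimethyl)silyl]oxy}methyl)-1-(iodomethyl)-5,8a-dimethyl-2-methylidene-1,2,4a,5,6,7,8,8a-octahydronaphthalene | C=C1C=C[C@@H]2[C@@](C)(CO[Si](C)(C)C(C)(C)C)CCC[C@@]2(C)[C@@H]1CI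
F11 | step 13 | sodium lithium dianion of methyl acetoacetate | [Na+].[Li+].[CH2-]C(=O)[CH-]C(=O)OC
F12 | step 13 | methyl 5-[(1R,4aS,5S,8aS)-5-({[tert-butyl(dimethyl)silyl]oxy}methyl)-5,8a-dimethyl-2-methylidene-1,2,4a,5,6,7,8,8a-octahydronaphthalen-1-yl]-3-oxopentanoate | C=C1C=C[C@@H]2[C@@](C)(CO[Si](C)(C)C(C)(C)C)CCC[C@@]2(C)[C@@H]1CCC(=O)CC(=O)OC
F13 | step 13 | methyl (2Z)-5-[(1R,4aS,5S,8aS)-5-({[tert-butyl(dimethyl)silyl]oxy}methyl)-5,8a-dimethyl-2-methylidene-1,2,4a,5,6,7,8,8a-octahydronaphthalen-1-yl]-3-{[(trifluoromethyl)sulfonyl]oxy}pent-2-enoate | C=C1C=C[C@@H]2[C@@](C)(CO[Si](C)(C)C(C)(C)C)CCC[C@@]2(C)[C@@H]1CC/C(OS(=O)(=O)C(F)(F)F)=C/C(=O)OC
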